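**Retrosynthetic overview**
1. Target ⇐ C7 acetylation of the macrocyclic 7,12-diol; the 14-membered ring is closed last, at C4–C5, by a nickel-catalysed electroreductive coupling of a primary alkyl iodide with an alkenyl iodide.
2. The diene is built on the open chain: C14–C1 by B-alkyl Suzuki coupling of a vinyl carbinol with a (Z)-bromoenyne (from bromoboration of 3-methylbut-1-yne), then C4–I by hydrozirconation/iodination.
3. The cis-tetrahydrofuran (first ring, sets C11 and C12) comes from osmium-catalysed oxidative cyclisation of a 7,8-diol onto a (Z)-trisubstituted alkene.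
4. C8 is set by chelation-controlled MeMgBr addition to an α-alkoxide ketone made from (3R)-3-hydroxyoxolan-2-one (the bought C7 centre) and a dienylmagnesium bromide.
5. The (Z)-alkene comes from nickel-catalysed ring opening of 5-methyl-2,3-dihydrofuran with vinylmagnesium bromide. Ring order: tetrahydrofuran first, macrocycle second.

Assumption and locants: (3R)-3-hydroxyoxolan-2-one and 1-bromoprop-1-yne are bought; C1–C14 are cembrane locants (C1 isopropyl; C4, C8, C12 methyl; C7 acetoxy; ether oxygen between C8 and C11).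

**Route**

Step 1
Reactants: 1 5-methyl-2,3-dihydrofuran; 2 vinylmagnesium bromide
Product: 3 (3Z)-4-methylhexa-3,5-dien-1-ol
Conditions: NiCl2(PPh3)2 (5 mol%), THF/PhMe, 80 °C; aq NH4Cl
Reagents that add atoms: none
Why: Nickel-catalysed Kumada-type coupling at the enol ether C–O bond (Wenkert ring opening) goes with retention at the alkene carbon, so the vinyl group stays cis to the CH2CH2O chain and the (Z)-alkene that becomes C11=C12 is fixed.

Step 2
Reactants: 3 (3Z)-4-methylhexa-3,5-dien-1-ol
Product: 4 (3Z)-6-bromo-3-methylhexa-1,3-diene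
Conditions: CBr4, PPh3, CH2Cl2, 0 °C
Reagents that add atoms: carbon tetrabromide, BrC(Br)(Br)Br
Why: Appel bromination of the primary alcohol under neutral conditions leaves the diene and its geometry untouched.

Step 3
Reactants: 4 (3Z)-6-bromo-3-methylhexa-1,3-diene; 5 (3R)-3-hydroxyoxolan-2-one
Product: 8 (3R,4S,7Z)-4,8-dimethyldeca-7,9-diene-1,3,4-triol, via dienylmagnesium bromide 6 (not isolated), via ring-opened hydroxy ketone 7 (not isolated)
Conditions: 4, Mg, THF, 35 °C; 5, tBuMgCl (1.0 equiv), THF, −78 °C, then 6 (1.1 equiv), −78 to −30 °C; MeMgBr (3 equiv), −78 to 0 °C; aq NH4Cl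
Reagents that add atoms: methylmagnesium bromide, C[Mg]Br
Why: Acylation of 6 by the lactone should stop after one addition because the magnesium hemiketalate is chelated to the neighbouring C7 alkoxide, and the ketone released on warming undergoes Cram chelate-controlled addition of MeMgBr from the side of the C7 hydrogen, which sets C8 (8S) from the bought C7 centre.

Step 4
Reactants: 8 (3R,4S,7Z)-4,8-dimethyldeca-7,9-diene-1,3,4-triol
Product: 9 (1R)-1-[(2S,5R)-5-[(2S)-2-hydroxybut-3-en-2-yl]-2-methyloxolan-2-yl]propane-1,3-diol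
Conditions: K2OsO2(OH)4 (5 mol%), pyridine N-oxide (3 equiv), citric acid, MeCN/H2O, 50 °C
Reagents that add atoms: pyridine N-oxide, [O-][n+]1ccccc1
Why: Donohoe-type osmium-catalysed oxidative cyclisation of a 5,6-dihydroxyalkene: the hexavalent osmium glycolate of the 7,8-diol is reoxidised and adds intramolecularly and syn across the tethered (Z)-alkene, so O8–C11 and O–C12 form on one face, the tetrahydrofuran is 2,5-cis and C11 and C12 come out (11R,12S).

Step 5
Reactants: 10 3-methylbut-1-yne
Product: 12 2-[(1Z)-2-bromo-3-methylbut-1-en-1-yl]-4,4,5,5-tetramethyl-1,3,2-dioxaborolane, via alkenyldibromoborane 11 (not isolated)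
Conditions: BBr3, CH2Cl2, −78 °C to rt; pinacol, 0 °C
Reagents that add atoms: boron tribromide, BrB(Br)Br; pinacol, CC(C)(O)C(C)(C)O
Why: syn-Bromoboration of a terminal alkyne puts Br on the internal and B on the terminal carbon on the same side, which later places C14 (in place of Br) cis to C3 (in place of B).

Step 6
Reactants: 12 2-[(1Z)-2-bromo-3-methylbut-1-en-1-yl]-4,4,5,5-tetramethyl-1,3,2-dioxaborolane; 13 1-bromoprop-1-yne
Product: 14 (3Z)-3-bromo-2-methylhept-3-en-5-yne
Conditions: Pd(PPh3)4 (5 mol%), K3PO4, THF/H2O, rt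
Reagents that add atoms: none
Why: Suzuki–Miyaura coupling of the alkenylboronate with the bromoalkyne goes with retention, and the hindered alkenyl C–Br bond survives because oxidative addition to the C(sp)–Br bond is much faster.

Step 7
Reactants: 9 (1R)-1-[(2S,5R)-5-[(2S)-2-hydroxybut-3-en-2-yl]-2-methyloxolan-2-yl]propane-1,3-diol; 14 (3Z)-3-bromo-2-methylhept-3-en-5-yne
Product: 16 (1R)-1-[(2S,5R)-5-[(2S,5E)-2-hydroxy-5-(propan-2-yl)non-5-en-7-yn-2-yl]-2-methyloxolan-2-yl]propane-1,3-diol, via alkylborane 15 (not isolated)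
Conditions: 9-BBN (4.5 equiv), THF, 0 °C to rt; then 14, PdCl2(dppf) (10 mol%), AsPh3, aq K3PO4, DMF, 50 °C
Reagents that add atoms: none
Why: Anti-Markovnikov hydroboration of the only monosubstituted alkene followed by B-alkyl Suzuki–Miyaura coupling forms C14–C1 with retention at the bromoalkene, so C14 ends cis to C3; the free hydroxyl groups only consume extra 9-BBN.

Step 8
Reactants: 16 (1R)-1-[(2S,5R)-5-[(2S,5E)-2-hydroxy-5-(propan-2-yl)non-5-en-7-yn-2-yl]-2-methyloxolan-2-yl]propane-1,3-diol
Product: 17 (1R)-3-iodo-1-[(2S,5R)-5-[(2S,5E)-2-hydroxy-5-(propan-2-yl)non-5-en-7-yn-2-yl]-2-methyloxolan-2-yl]propan-1-ol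
Conditions: PPh3, I2, imidazole, THF/MeCN, 0 °C
Reagents that add atoms: iodine, II
Why: Appel-type iodination is selective for the primary C5 hydroxyl over the hindered secondary C7 and tertiary C12 hydroxyls.

Step 9
Reactants: 17 (1R)-3-iodo-1-[(2S,5R)-5-[(2S,5E)-2-hydroxy-5-(propan-2-yl)non-5-en-7-yn-2-yl]-2-methyloxolan-2-yl]propan-1-ol
Product: 19 (1R)-3-iodo-1-[(2S,5R)-5-[(2S,5E,7E)-2-hydroxy-8-iodo-5-(propan-2-yl)nona-5,7-dien-2-yl]-2-methyloxolan-2-yl]propan-1-ol, via Cp2Zr(Cl)-dienyl adduct 18 (not isolated)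
Conditions: Cp2Zr(H)Cl (4 equiv), THF, rt; I2, 0 °C
Reagents that add atoms: iodine, II
Why: syn-Hydrozirconation of the methyl-capped alkyne puts zirconium on the less hindered methyl-bearing carbon (C4) and iodinolysis goes with retention, giving the alkenyl iodide with iodine trans to C2 as needed for the 3E alkene.

Step 10
Reactants: 19 (1R)-3-iodo-1-[(2S,5R)-5-[(2S,5E,7E)-2-hydroxy-8-iodo-5-(propan-2-yl)nona-5,7-dien-2-yl]-2-methyloxolan-2-yl]propan-1-ol
Product: 20 (1S,2R,5E,7E,11S,12R)-1,5,11-trimethyl-8-(propan-2-yl)-15-oxabicyclo[10.2.1]pentadeca-5,7-diene-2,11-diol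
Conditions: NiBr2(dme) (30 mol%), 4,4'-di-tert-butyl-2,2'-bipyridine, nBu4NI, DMA, undivided cell, Zn anode, carbon-foam cathode at −1.3 V vs Ag/AgCl, 19 added over 12 h (2 mM), 25 °C
Reagents that add atoms: none
Why: Proposed new method: an intramolecular, ring-closing version of the nickel-catalysed reductive cross-electrophile coupling of alkyl halides with alkenyl halides (closest known reaction: the intermolecular coupling with zinc powder or a cathode as reductant), in which zerovalent nickel adds to the alkenyl C–I bond with retention, the alkenylnickel iodide is reduced at the cathode to monovalent alkenylnickel, this abstracts iodine from the tethered primary C–I bond and captures the C5 radical it has just made, and the trivalent alkyl(alkenyl)nickel eliminates the C4–C5 bond; because the radical is born at the metal that already holds the alkenyl partner and the substrate is kept near 2 mM, ring closure should outrun dimerisation and hydrogen abstraction, electrolysis avoids the triplet sensitisers that would scramble the diene, and no stereocentre is formed while both alkene geometries are kept.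

Step 11
Reactants: 20 (1S,2R,5E,7E,11S,12R)-1,5,11-trimethyl-8-(propan-2-yl)-15-oxabicyclo[10.2.1]pentadeca-5,7-diene-2,11-diol
Product: 21 (1S,2R,5E,7E,11S,12R)-11-hydroxy-1,5,11-trimethyl-8-(propan-2-yl)-15-oxabicyclo[10.2.1]pentadeca-5,7-dien-2-yl acetate
Conditions: Ac2O (1.5 equiv), pyridine, DMAP (5 mol%), CH2Cl2, 0 °C to rt
Reagents that add atoms: acetic anhydride, CC(=O)OC(C)=O
Why: Nucleophile-catalysed acetylation takes the secondary C7 hydroxyl and leaves the tertiary C12 hydroxyl free, giving the target (7R,8S,11R,12S).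

**Compound list**
1 | 5-methyl-2,3-dihydrofuran | CC1=CCCO1 | starting material
2 | vinylmagnesium bromide | C=C[Mg]Br | starting material
3 | (3Z)-4-methylhexa-3,5-dien-1-ol | OCC/C=C(\C=C)C | intermediate
4 | (3Z)-6-bromo-3-methylhexa-1,3-diene | BrCC/C=C(\C=C)C | intermediate
5 | (3R)-3-hydroxyoxolan-2-one | O[C@@H]1CCOC1=O | starting material
6 | [(3Z)-4-methylhexa-3,5-dien-1-yl]magnesium bromide | Br[Mg]CC/C=C(\C=C)C | intermediate (not isolated)
7 | (3R,7Z)-1,3-dihydroxy-8-methyldeca-7,9-dien-4-one, present as its magnesium alkoxide | OCC[C@@H](O)C(=O)CC/C=C(\C=C)C | intermediate (not isolated)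
8 | (3R,4S,7Z)-4,8-dimethyldeca-7,9-diene-1,3,4-triol | OCC[C@@H](O)[C@@](C)(O)CC/C=C(\C=C)C | intermediate
9 | (1R)-1-[(2S,5R)-5-[(2S)-2-hydroxybut-3-en-2-yl]-2-methyloxolan-2-yl]propane-1,3-diol | OCC[C@@H](O)[C@]1(C)CC[C@@H](O1)[C@@](C)(O)C=C | intermediate
10 | 3-methylbut-1-yne | CC(C)C#C | starting material
11 | dibromo[(1Z)-2-bromo-3-methylbut-1-en-1-yl]borane | CC(C)/C(Br)=C/B(Br)Br | intermediate (not isolated)
12 | 2-[(1Z)-2-bromo-3-methylbut-1-en-1-yl]-4,4,5,5-tetramethyl-1,3,2-dioxaborolane | CC(C)/C(Br)=C/B1OC(C)(C)C(C)(C)O1 | intermediate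
13 | 1-bromoprop-1-yne | CC#CBr | starting material
14 | (3Z)-3-bromo-2-methylhept-3-en-5-yne | CC#C/C=C(\Br)C(C)C | intermediate
15 | 9-borabicyclo[3.3.1]nonan-9-yl adduct at the terminal alkene carbon (C14) of 9, hydroxyl groups shown free | OCC[C@@H](O)[C@]1(C)CC[C@@H](O1)[C@@](C)(O)CCB1C2CCCC1CCC2 | intermediate (not isolated)
16 | (1R)-1-[(2S,5R)-5-[(2S,5E)-2-hydroxy-5-(propan-2-yl)non-5-en-7-yn-2-yl]-2-methyloxolan-2-yl]propane-1,3-diol | OCC[C@@H](O)[C@]1(C)CC[C@@H](O1)[C@@](C)(O)CC/C(C(C)C)=C\C#CC | intermediate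
17 | (1R)-3-iodo-1-[(2S,5R)-5-[(2S,5E)-2-hydroxy-5-(propan-2-yl)non-5-en-7-yn-2-yl]-2-methyloxolan-2-yl]propan-1-ol | ICC[C@@H](O)[C@]1(C)CC[C@@H](O1)[C@@](C)(O)CC/C(C(C)C)=C\C#CC | intermediate
18 | Cp2Zr(Cl) adduct of 17 with zirconium on C4 trans to C2, hydroxyl groups shown free | ICC[C@@H](O)[C@]1(C)CC[C@@H](O1)[C@@](C)(O)CC/C(C(C)C)=C\C=C(\[Zr](Cl)(C1C=CC=C1)C1C=CC=C1)C | intermediate (not isolated)
19 | (1R)-3-iodo-1-[(2S,5R)-5-[(2S,5E,7E)-2-hydroxy-8-iodo-5-(propan-2-yl)nona-5,7-dien-2-yl]-2-methyloxolan-2-yl]propan-1-ol | ICC[C@@H](O)[C@]1(C)CC[C@@H](O1)[C@@](C)(O)CC/C(C(C)C)=C\C=C(\I)C | intermediate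
20 | (1S,2R,5E,7E,11S,12R)-1,5,11-trimethyl-8-(propan-2-yl)-15-oxabicyclo[10.2.1]pentadeca-5,7-diene-2,11-diol | O[C@@H]1CC/C(C)=C/C=C(/C(C)C)CC[C@](C)(O)[C@H]2CC[C@]1(C)O2 | intermediate
21 | (1S,2R,5E,7E,11S,12R)-11-hydroxy-1,5,11-trimethyl-8-(propan-2-yl)-15-oxabicyclo[10.2.1]pentadeca-5,7-dien-2-yl acetate | CC(=O)O[C@@H]1CC/C(C)=C/C=C(/C(C)C)CC[C@](C)(O)[C@H]2CC[C@]1(C)O2 | target

**Step count**
Total: 11 steps (9 in the main line, 2 for bromoenyne 14). Longest linear sequence: 9 steps (1, 2, 3, 4, 7, 8, 9, 10, 11).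

**Steps most likely to fail**

Step 10 (the proposed new ring closure). Risks are reduction of the C5 radical, dimerisation, or slow closure of the 14-membered ring. The fallback uses known two-electron chemistry. It sets out from 19. Both hydroxyl groups are silylated (TESOTf, 2,6-lutidine, CH2Cl2) to give the 7,12-bis(triethylsilyl) ether of 19 F1. Zinc is inserted into the primary C–I bond only (Zn dust, LiCl, THF, 25 °C; the alkenyl iodide does not react at this temperature) to give the alkylzinc iodide F2. The ring is closed by intramolecular Negishi coupling (Pd(PPh3)4, THF/NMP, slow addition, 50 °C) to give the 7,12-bis(triethylsilyl) ether of 20 F3. Removal of the silyl groups (HF·pyridine) comes back to the route at 20.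

Step 4 (oxidative cyclisation next to a conjugated vinyl group). The reacting alkene is part of a 1,3-diene, and the free vinyl group may be dihydroxylated or divert the osmium. The fallback reverses the order of coupling and cyclisation. It sets out from 8. The terminal vinyl group of the diene is hydroborated with 9-BBN to give the 9-borabicyclo[3.3.1]nonan-9-yl adduct at the terminal carbon of 8 F4. This is coupled with 14 (PdCl2(dppf), AsPh3, aq K3PO4) to give (3R,4S,7Z,11E)-4,8-dimethyl-11-(propan-2-yl)pentadeca-7,11-dien-13-yne-1,3,4-triol F5. Its (Z)-alkene is now isolated, and the same osmium-catalysed oxidative cyclisation comes back to the route at 16.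

Step 3 (one-pot double addition to the lactone). Risks are double addition of 6 or of MeMgBr, or incomplete collapse of the hemiketalate. The fallback stops cleanly at the ketone through a Weinreb amide. It sets out from 5, which is opened with AlMe3 and MeNH(OMe)·HCl to give (2R)-2,4-dihydroxy-N-methoxy-N-methylbutanamide F6. After deprotonation with tBuMgCl (2 equiv) this takes up 6 once, and 7 is isolated as its cyclic hemiketal. Separate treatment with MeMgBr (4 equiv, −78 to 0 °C) comes back to the route at 8.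

**Further compounds**
F1 | step 10 | 7,12-bis(triethylsilyl) ether of 19 | ICC[C@@H](O[Si](CC)(CC)CC)[C@]1(C)CC[C@@H](O1)[C@@](C)(O[Si](CC)(CC)CC)CC/C(C(C)C)=C\C=C(\I)C
F2 | step 10 | alkylzinc iodide from F1 | I[Zn]CC[C@@H](O[Si](CC)(CC)CC)[C@]1(C)CC[C@@H](O1)[C@@](C)(O[Si](CC)(CC)CC)CC/C(C(C)C)=C\C=C(\I)C
F3 | step 10 | 7,12-bis(triethylsilyl) ether of 20 | CC[Si](CC)(CC)O[C@@H]1CC/C(C)=C/C=C(/C(C)C)CC[C@](C)(O[Si](CC)(CC)CC)[C@H]2CC[C@]1(C)O2
F4 | step 4 | 9-borabicyclo[3.3.1]nonan-9-yl adduct at the terminal carbon of 8 | OCC[C@@H](O)[C@@](C)(O)CC/C=C(\CCB1C2CCCC1CCC2)C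
F5 | step 4 | (3R,4S,7Z,11E)-4,8-dimethyl-11-(propan-2-yl)pentadeca-7,11-dien-13-yne-1,3,4-triol | OCC[C@@H](O)[C@@](C)(O)CC/C=C(\CC/C(C(C)C)=C\C#CC)C
F6 | step 3 | (2R)-2,4-dihydroxy-N-methoxy-N-methylbutanamide | CON(C)C(=O)[C@H](O)CCO
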